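**Plan**
- Retrosynthesis: the last cut removes the twenty O-alkyl groups (19 OMe, 1 OEt) of a protected octamer. Ring D (D1 = carbon bound to the ring C oxygen, D4 = carbon bound to the ring E oxygen) is then cut at three C–C bonds, D2–D3, D1–D6 and D3–D4.
- Enabling feature: ring D bears oxygen at D1, D3, D4, D5 and hydrogen at D2, D6. This is the pattern assembled from an aryloxyacetylene (D1, D2) and a 3-alkoxy-4-aryloxycyclobutenone (D3 = carbonyl carbon, D4, D5, D6), so both bridging oxygens of ring D are in place before the ring exists.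
- Fragments: every other diaryl ether C–O bond is cut to a phenol plus a bromobenzaldehyde (Ullmann coupling). The formyl group then becomes the next phenol (Dakin oxidation).
- Forward: rings are joined A→B→C (then ring C OH → O–C≡CH) and H→G→F→E (then ring E OH → OCH2CO2H → ketene → cyclobutenone). Ring D is the only ring built, in step 18, and BBr3 then frees all hydroxyls.
- Stereochemistry: the target is achiral. The cyclobutenone is used as the racemate and its stereocentre vanishes on aromatisation.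

Key step: step 18

Assumption: the three bromobenzaldehyde building blocks used in steps 3, 9 and 11 are taken as purchasable. "E-F-G-H aryloxy" and "A-B-C aryloxy" denote the fully O-methylated oligomer residues drawn in the compound list.

**Route**

Step 1
Reactants: 1 5-bromo-1,2,3-trimethoxybenzene
Product: 3 6-bromo-2,3,4-trimethoxybenzaldehyde, via chloro ether 2 (not isolated)
Conditions: Cl2CHOMe, TiCl4, CH2Cl2, −10 to 0 °C; then ice water
Reagents that add atoms: dichloromethyl methyl ether, COC(Cl)Cl; water, O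
Why: Rieche formylation; the two free ring positions of 1 are equivalent and each lies ortho and para to methoxy groups, so a single aldehyde with bromine ortho to the formyl group should result after hydrolysis of the racemic chloro ether.

Step 2
Reactants: 4 2,4,6-trimethoxybenzaldehyde
Product: 6 2,4,6-trimethoxyphenol, via 2,4,6-trimethoxyphenyl formate 5 (not isolated)
Conditions: mCPBA, CH2Cl2, 0 °C to rt; aq. NaHCO3 wash; then K2CO3 (cat.), MeOH, rt
Reagents that add atoms: mCPBA, OOC(=O)c1cccc(Cl)c1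
Why: Dakin-type Baeyer–Villiger oxidation, in which the electron-rich aryl group migrates in preference to hydrogen and the aryl formate is cleaved by methanolysis.

Step 3
Reactants: 6 2,4,6-trimethoxyphenol; 7 4-bromo-2,6-dimethoxybenzaldehyde
Product: 8 2,6-dimethoxy-4-(2,4,6-trimethoxyphenoxy)benzaldehyde (A-B aldehyde)
Conditions: CuI (10 mol%), picolinic acid (20 mol%), K3PO4, DMSO, 90 °C, argon
Reagents that add atoms: none
Why: Ullmann diaryl ether coupling; the copper–picolinate system accepts the 2,6-disubstituted phenoxide of 6, and the bromide of 7 is unhindered and activated by the para formyl group.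

Step 4
Reactants: 8 A-B aldehyde
Product: 10 2,6-dimethoxy-4-(2,4,6-trimethoxyphenoxy)phenol (A-B phenol), via A-B aryl formate 9 (not isolated)
Conditions: mCPBA, CH2Cl2, 0 °C to rt; aq. NaHCO3 wash; then K2CO3 (cat.), MeOH, rt
Reagents that add atoms: mCPBA, OOC(=O)c1cccc(Cl)c1
Why: Dakin-type Baeyer–Villiger oxidation; the aryl group flanked by two methoxy groups and para to an aryloxy group migrates readily, and methanolysis of the formate frees the ring B phenol.

Step 5
Reactants: 10 A-B phenol; 3 6-bromo-2,3,4-trimethoxybenzaldehyde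
Product: 11 6-[2,6-dimethoxy-4-(2,4,6-trimethoxyphenoxy)phenoxy]-2,3,4-trimethoxybenzaldehyde (A-B-C aldehyde)
Conditions: CuI (10 mol%), picolinic acid (20 mol%), K3PO4, DMSO, 100 °C, argon
Reagents that add atoms: none
Why: Ullmann diaryl ether coupling; the ortho formyl group of 3 assists oxidative addition at the neighbouring C–Br bond, which offsets the 2,6-dimethoxy substitution of the phenoxide.

Step 6
Reactants: 11 A-B-C aldehyde
Product: 13 6-[2,6-dimethoxy-4-(2,4,6-trimethoxyphenoxy)phenoxy]-2,3,4-trimethoxyphenol (A-B-C phenol), via A-B-C aryl formate 12 (not isolated)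
Conditions: mCPBA, CH2Cl2, 0 °C to rt; aq. NaHCO3 wash; then K2CO3 (cat.), MeOH, rt
Reagents that add atoms: mCPBA, OOC(=O)c1cccc(Cl)c1
Why: Dakin-type Baeyer–Villiger oxidation of a 2-alkoxy-6-aryloxybenzaldehyde, where aryl migration is strongly favoured, followed by formate methanolysis; this places the ring C hydroxyl between the ring B oxygen and a methoxy group.

Step 7
Reactants: 13 A-B-C phenol; 14 trichloroethylene
Product: 15 (E)-1,2-dichlorovinyl ether of the A-B-C phenol
Conditions: K2CO3, DMF, 70 °C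
Reagents that add atoms: none
Why: Base-mediated addition of a phenoxide to dichloroacetylene formed in the flask from trichloroethylene; anti addition of ArO and H accounts for the E geometry of the 1,2-dichlorovinyl ether.

Step 8
Reactants: 15 (E)-1,2-dichlorovinyl ether
Product: 18 ethynyl ether of the A-B-C phenol (A-B-C ynol ether), via chloroethynyl ether 16 (not isolated), via lithium aryloxyacetylide 17 (not isolated)
Conditions: n-BuLi (2.3 equiv), THF, −78 to −40 °C; then H2O, −40 °C; cold work-up, used at once as a toluene solution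
Reagents that add atoms: none
Why: Elimination and halogen–lithium exchange route to ynol ethers; n-BuLi dehydrochlorinates 15 to the chloroalkyne, chlorine–lithium exchange gives the acetylide, and protonation should give the terminal aryl ynol ether, which has no alkyl C–H for retro-ene loss.

Step 9
Reactants: 19 3,4,5-trimethoxyphenol; 20 2-bromo-3,4,5-trimethoxybenzaldehyde
Product: 21 3,4,5-trimethoxy-2-(3,4,5-trimethoxyphenoxy)benzaldehyde (G-H aldehyde)
Conditions: CuI (20 mol%), picolinic acid (40 mol%), K3PO4, DMSO, 110 °C, argon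
Reagents that add atoms: none
Why: Ullmann diaryl ether coupling of an unhindered, electron-rich phenol with a bromide whose ortho formyl group assists the copper insertion, as in the classical couplings of 2-bromo-3,4,5-trimethoxybenzoyl compounds.

Step 10
Reactants: 21 G-H aldehyde
Product: 23 3,4,5-trimethoxy-2-(3,4,5-trimethoxyphenoxy)phenol (G-H phenol), via G-H aryl formate 22 (not isolated)
Conditions: mCPBA, CH2Cl2, 0 °C to rt; aq. NaHCO3 wash; then K2CO3 (cat.), MeOH, rt
Reagents that add atoms: mCPBA, OOC(=O)c1cccc(Cl)c1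
Why: Dakin-type Baeyer–Villiger oxidation; the ortho aryloxy and para methoxy groups direct aryl migration, and the formate is removed by methanolysis.

Step 11
Reactants: 23 G-H phenol; 24 3-bromo-4,5-dimethoxybenzaldehyde
Product: 25 3,4-dimethoxy-5-[3,4,5-trimethoxy-2-(3,4,5-trimethoxyphenoxy)phenoxy]benzaldehyde (F-G-H aldehyde)
Conditions: CuI (10 mol%), picolinic acid (20 mol%), K3PO4, DMSO, 100 °C, argon
Reagents that add atoms: none
Why: Ullmann diaryl ether coupling between a phenol and an aryl bromide that each carry only one ortho substituent, well within the scope of the copper–picolinate system.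

Step 12
Reactants: 25 F-G-H aldehyde
Product: 27 3,4-dimethoxy-5-[3,4,5-trimethoxy-2-(3,4,5-trimethoxyphenoxy)phenoxy]phenol (F-G-H phenol), via F-G-H aryl formate 26 (not isolated)
Conditions: mCPBA, CH2Cl2, 0 °C to rt; aq. NaHCO3 wash; then K2CO3 (cat.), MeOH, rt
Reagents that add atoms: mCPBA, OOC(=O)c1cccc(Cl)c1
Why: Dakin-type Baeyer–Villiger oxidation; the para methoxy group supports aryl migration as it does in the known conversion of 3,4,5-trimethoxybenzaldehyde into the phenol.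

Step 13
Reactants: 27 F-G-H phenol; 3 6-bromo-2,3,4-trimethoxybenzaldehyde
Product: 28 2,3,4-trimethoxy-6-(F-G-H aryloxy)benzaldehyde (E-F-G-H aldehyde)
Conditions: CuI (10 mol%), picolinic acid (20 mol%), K3PO4, DMSO, 100 °C, argon
Reagents that add atoms: none
Why: Ullmann diaryl ether coupling of a phenol without ortho substituents with the ortho-formyl-activated bromide 3, the least hindered coupling of the route.

Step 14
Reactants: 28 E-F-G-H aldehyde
Product: 30 2,3,4-trimethoxy-6-(F-G-H aryloxy)phenol (E-F-G-H phenol), via E-F-G-H aryl formate 29 (not isolated)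
Conditions: mCPBA, CH2Cl2, 0 °C to rt; aq. NaHCO3 wash; then K2CO3 (cat.), MeOH, rt
Reagents that add atoms: mCPBA, OOC(=O)c1cccc(Cl)c1
Why: Dakin-type Baeyer–Villiger oxidation of a 2-alkoxy-6-aryloxybenzaldehyde followed by formate methanolysis; this puts the ring E hydroxyl between the ring F oxygen and a methoxy group.

Step 15
Reactants: 30 E-F-G-H phenol; 31 ethyl bromoacetate
Product: 32 ethyl (E-F-G-H aryloxy)acetate
Conditions: K2CO3, DMF, 60 °C
Reagents that add atoms: none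
Why: Williamson ether synthesis; the primary α-bromo ester is reactive enough to alkylate the phenoxide despite its two ortho substituents.

Step 16
Reactants: 32 ethyl (E-F-G-H aryloxy)acetate
Product: 33 (E-F-G-H aryloxy)acetic acid
Conditions: LiOH, THF/H2O, rt; then 1 M HCl
Reagents that add atoms: lithium hydroxide, [Li+].[OH-]
Why: Ester saponification, to which the aryl methyl ethers and diaryl ethers are inert.

Step 17
Reactants: 33 (E-F-G-H aryloxy)acetic acid; 34 ethoxyacetylene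
Product: 37 racemic 3-ethoxy-4-(E-F-G-H aryloxy)cyclobut-2-en-1-one, via acid chloride 35 (not isolated), via aryloxyketene 36 (not isolated)
Conditions: (COCl)2, DMF (cat.), CH2Cl2, 0 °C to rt, evaporate; then 34 (3 equiv), Et3N (slow addition), CH2Cl2, 0 °C to rt; chromatography on Et3N-deactivated silica
Reagents that add atoms: none
Why: Ketene–alkyne (2+2) cycloaddition; the aryloxyketene formed by dehydrochlorination of the acid chloride is attacked at its carbonyl carbon by the nucleophilic terminal carbon of ethoxyacetylene, which fixes the 3-ethoxy-4-aryloxy pattern, and the new C4 stereocentre forms as the racemate and needs no control.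

Step 18
Reactants: 18 A-B-C ynol ether; 37 racemic 3-ethoxy-4-(E-F-G-H aryloxy)cyclobut-2-en-1-one
Product: 42 nonadeca-O-methyl mono-O-ethyl octamer with free ring D phenol, via vinylketene 38 (not isolated), via 4-vinylcyclobutenone 39 (not isolated), via dienylketene 40 (not isolated), via cyclohexa-2,4-dienone 41 (not isolated)
Conditions: 18 (1.3 equiv), toluene, 90 °C then 110 °C, argon
Reagents that add atoms: none
Why: Thermal four-electron electrocyclic opening of 37, with the C4 aryloxy group rotating outward, gives vinylketene 38; the terminal carbon of 18, made nucleophilic by its oxygen, adds to the ketene carbonyl carbon and the (2+2) cycloaddition closes 4-vinylcyclobutenone 39 (new bonds D2–D3 and D1–D6). A second four-electron opening gives dienylketene 40, whose thermal disrotatory six-electron electrocyclisation joins the ketene carbon to the carbon bearing the ring E oxygen (bond D3–D4) and closes the six-membered ring D as dienone 41, which tautomerises to phenol 42. This is the Danheiser benzannulation of a cyclobutenone with an ynol ether. The sp3 centres on the way (in 37, 39 and 41) are racemic and are erased by aromatisation, so no stereocentre is set. The selectivity needed is the orientation of the ketene–alkyne cycloaddition, secured by the polarisation of the ynol ether: it places the ring C oxygen at D1, meta to the new hydroxyl at D3 and para to the ring E oxygen at D4, with hydrogen at D2 and D6 and ethoxy at D5.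

Step 19
Reactants: 42 protected octamer
Product: 43 CNP0309601.0 (free octamer, 21 hydroxyl groups)
Conditions: BBr3 (excess), CH2Cl2, −78 °C to rt; then H2O, 0 °C; isolation under argon (reversed phase or Sephadex LH-20)
Reagents that add atoms: none
Why: Lewis-acid ether cleavage with BBr3; bromide attacks the methyl and ethyl groups of the boron-complexed ethers, while the diaryl ether bonds, which offer no alkyl carbon, stay intact.

**Compound list**
1 | 5-bromo-1,2,3-trimethoxybenzene | COc1cc(Br)cc(OC)c1OC | starting material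
2 | 1-bromo-2-[chloro(methoxy)methyl]-3,4,5-trimethoxybenzene (racemic chloro ether) | COC(Cl)c1c(Br)cc(OC)c(OC)c1OC | intermediate
3 | 6-bromo-2,3,4-trimethoxybenzaldehyde | COc1cc(Br)c(C=O)c(OC)c1OC | intermediate
4 | 2,4,6-trimethoxybenzaldehyde | COc1cc(OC)c(C=O)c(OC)c1 | starting material
5 | 2,4,6-trimethoxyphenyl formate | COc1cc(OC)c(OC=O)c(OC)c1 | intermediate
6 | 2,4,6-trimethoxyphenol (ring A) | COc1cc(OC)c(O)c(OC)c1 | intermediate
7 | 4-bromo-2,6-dimethoxybenzaldehyde | COc1cc(Br)cc(OC)c1C=O | starting material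
8 | 2,6-dimethoxy-4-(2,4,6-trimethoxyphenoxy)benzaldehyde (A-B aldehyde) | COc1cc(OC)c(Oc2cc(OC)c(C=O)c(OC)c2)c(OC)c1 | intermediate
9 | 2,6-dimethoxy-4-(2,4,6-trimethoxyphenoxy)phenyl formate (A-B aryl formate) | COc1cc(OC)c(Oc2cc(OC)c(OC=O)c(OC)c2)c(OC)c1 | intermediate
10 | 2,6-dimethoxy-4-(2,4,6-trimethoxyphenoxy)phenol (A-B phenol) | COc1cc(OC)c(Oc2cc(OC)c(O)c(OC)c2)c(OC)c1 | intermediate
11 | 6-[2,6-dimethoxy-4-(2,4,6-trimethoxyphenoxy)phenoxy]-2,3,4-trimethoxybenzaldehyde (A-B-C aldehyde) | COc1cc(OC)c(Oc2cc(OC)c(Oc3cc(OC)c(OC)c(OC)c3C=O)c(OC)c2)c(OC)c1 | intermediate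
12 | 6-[2,6-dimethoxy-4-(2,4,6-trimethoxyphenoxy)phenoxy]-2,3,4-trimethoxyphenyl formate (A-B-C aryl formate) | COc1cc(OC)c(Oc2cc(OC)c(Oc3cc(OC)c(OC)c(OC)c3OC=O)c(OC)c2)c(OC)c1 | intermediate
13 | 6-[2,6-dimethoxy-4-(2,4,6-trimethoxyphenoxy)phenoxy]-2,3,4-trimethoxyphenol (A-B-C phenol) | COc1cc(OC)c(Oc2cc(OC)c(Oc3cc(OC)c(OC)c(OC)c3O)c(OC)c2)c(OC)c1 | intermediate
14 | trichloroethylene | ClC=C(Cl)Cl | starting material
15 | (E)-1,2-dichlorovinyl ether of A-B-C phenol 13 | COc1cc(OC)c(Oc2cc(OC)c(Oc3cc(OC)c(OC)c(OC)c3O/C(Cl)=C\Cl)c(OC)c2)c(OC)c1 | intermediate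
16 | chloroethynyl ether of A-B-C phenol 13 | COc1cc(OC)c(Oc2cc(OC)c(Oc3cc(OC)c(OC)c(OC)c3OC#CCl)c(OC)c2)c(OC)c1 | intermediate
17 | lithium acetylide of the A-B-C ethynyl ether | COc1cc(OC)c(Oc2cc(OC)c(Oc3cc(OC)c(OC)c(OC)c3OC#C[Li])c(OC)c2)c(OC)c1 | intermediate
18 | ethynyl ether of A-B-C phenol 13 (A-B-C ynol ether) | COc1cc(OC)c(Oc2cc(OC)c(Oc3cc(OC)c(OC)c(OC)c3OC#C)c(OC)c2)c(OC)c1 | intermediate
19 | 3,4,5-trimethoxyphenol (ring H) | COc1cc(O)cc(OC)c1OC | starting material
20 | 2-bromo-3,4,5-trimethoxybenzaldehyde | COc1cc(C=O)c(Br)c(OC)c1OC | starting material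
21 | 3,4,5-trimethoxy-2-(3,4,5-trimethoxyphenoxy)benzaldehyde (G-H aldehyde) | COc1cc(Oc2c(C=O)cc(OC)c(OC)c2OC)cc(OC)c1OC | intermediate
22 | 3,4,5-trimethoxy-2-(3,4,5-trimethoxyphenoxy)phenyl formate (G-H aryl formate) | COc1cc(Oc2c(OC=O)cc(OC)c(OC)c2OC)cc(OC)c1OC | intermediate
23 | 3,4,5-trimethoxy-2-(3,4,5-trimethoxyphenoxy)phenol (G-H phenol) | COc1cc(Oc2c(O)cc(OC)c(OC)c2OC)cc(OC)c1OC | intermediate
24 | 3-bromo-4,5-dimethoxybenzaldehyde | COc1cc(C=O)cc(Br)c1OC | starting material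
25 | 3,4-dimethoxy-5-[3,4,5-trimethoxy-2-(3,4,5-trimethoxyphenoxy)phenoxy]benzaldehyde (F-G-H aldehyde) | O=Cc1cc(OC)c(OC)c(Oc2cc(OC)c(OC)c(OC)c2Oc2cc(OC)c(OC)c(OC)c2)c1 | intermediate
26 | 3,4-dimethoxy-5-[3,4,5-trimethoxy-2-(3,4,5-trimethoxyphenoxy)phenoxy]phenyl formate (F-G-H aryl formate) | O=COc1cc(OC)c(OC)c(Oc2cc(OC)c(OC)c(OC)c2Oc2cc(OC)c(OC)c(OC)c2)c1 | intermediate
27 | 3,4-dimethoxy-5-[3,4,5-trimethoxy-2-(3,4,5-trimethoxyphenoxy)phenoxy]phenol (F-G-H phenol) | Oc1cc(OC)c(OC)c(Oc2cc(OC)c(OC)c(OC)c2Oc2cc(OC)c(OC)c(OC)c2)c1 | intermediate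
28 | 2,3,4-trimethoxy-6-(F-G-H aryloxy)benzaldehyde (E-F-G-H aldehyde) | O=Cc1c(Oc2cc(OC)c(OC)c(Oc3cc(OC)c(OC)c(OC)c3Oc3cc(OC)c(OC)c(OC)c3)c2)cc(OC)c(OC)c1OC | intermediate
29 | 2,3,4-trimethoxy-6-(F-G-H aryloxy)phenyl formate (E-F-G-H aryl formate) | O=COc1c(Oc2cc(OC)c(OC)c(Oc3cc(OC)c(OC)c(OC)c3Oc3cc(OC)c(OC)c(OC)c3)c2)cc(OC)c(OC)c1OC | intermediate
30 | 2,3,4-trimethoxy-6-(F-G-H aryloxy)phenol (E-F-G-H phenol) | Oc1c(Oc2cc(OC)c(OC)c(Oc3cc(OC)c(OC)c(OC)c3Oc3cc(OC)c(OC)c(OC)c3)c2)cc(OC)c(OC)c1OC | intermediate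
31 | ethyl bromoacetate | CCOC(=O)CBr | starting material
32 | ethyl (E-F-G-H aryloxy)acetate | CCOC(=O)COc1c(Oc2cc(OC)c(OC)c(Oc3cc(OC)c(OC)c(OC)c3Oc3cc(OC)c(OC)c(OC)c3)c2)cc(OC)c(OC)c1OC | intermediate
33 | (E-F-G-H aryloxy)acetic acid | OC(=O)COc1c(Oc2cc(OC)c(OC)c(Oc3cc(OC)c(OC)c(OC)c3Oc3cc(OC)c(OC)c(OC)c3)c2)cc(OC)c(OC)c1OC | intermediate
34 | ethoxyacetylene | CCOC#C | starting material
35 | (E-F-G-H aryloxy)acetyl chloride | ClC(=O)COc1c(Oc2cc(OC)c(OC)c(Oc3cc(OC)c(OC)c(OC)c3Oc3cc(OC)c(OC)c(OC)c3)c2)cc(OC)c(OC)c1OC | intermediate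
36 | (E-F-G-H aryloxy)ketene | O=C=COc1c(Oc2cc(OC)c(OC)c(Oc3cc(OC)c(OC)c(OC)c3Oc3cc(OC)c(OC)c(OC)c3)c2)cc(OC)c(OC)c1OC | intermediate
37 | racemic 3-ethoxy-4-(E-F-G-H aryloxy)cyclobut-2-en-1-one | CCOC1=CC(=O)C1Oc1c(Oc2cc(OC)c(OC)c(Oc3cc(OC)c(OC)c(OC)c3Oc3cc(OC)c(OC)c(OC)c3)c2)cc(OC)c(OC)c1OC | intermediate
38 | (Z)-3-ethoxy-4-(E-F-G-H aryloxy)buta-1,3-dien-1-one (vinylketene; aryloxy trans to the ketene-bearing carbon) | O=C=C/C(OCC)=C/Oc1c(Oc2cc(OC)c(OC)c(Oc3cc(OC)c(OC)c(OC)c3Oc3cc(OC)c(OC)c(OC)c3)c2)cc(OC)c(OC)c1OC | intermediate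
39 | racemic 3-(A-B-C aryloxy)-4-[(Z)-1-ethoxy-2-(E-F-G-H aryloxy)vinyl]cyclobut-2-en-1-one (4-vinylcyclobutenone) | O=C4C=C(Oc1c(Oc2c(OC)cc(Oc3c(OC)cc(OC)cc3OC)cc2OC)cc(OC)c(OC)c1OC)C4/C(OCC)=C/Oc1c(Oc2cc(OC)c(OC)c(Oc3cc(OC)c(OC)c(OC)c3Oc3cc(OC)c(OC)c(OC)c3)c2)cc(OC)c(OC)c1OC | intermediate
40 | (3E,5Z)-3-(A-B-C aryloxy)-5-ethoxy-6-(E-F-G-H aryloxy)hexa-1,3,5-trien-1-one (dienylketene; ketene carbon and C5 cis across C3=C4) | O=C=C/C(Oc1c(Oc2c(OC)cc(Oc3c(OC)cc(OC)cc3OC)cc2OC)cc(OC)c(OC)c1OC)=C\C(OCC)=C\Oc1c(Oc2cc(OC)c(OC)c(Oc3cc(OC)c(OC)c(OC)c3Oc3cc(OC)c(OC)c(OC)c3)c2)cc(OC)c(OC)c1OC | intermediate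
41 | racemic 3-(A-B-C aryloxy)-5-ethoxy-6-(E-F-G-H aryloxy)cyclohexa-2,4-dien-1-one | O=C4C=C(Oc1c(Oc2c(OC)cc(Oc3c(OC)cc(OC)cc3OC)cc2OC)cc(OC)c(OC)c1OC)C=C(OCC)C4Oc1c(Oc2cc(OC)c(OC)c(Oc3cc(OC)c(OC)c(OC)c3Oc3cc(OC)c(OC)c(OC)c3)c2)cc(OC)c(OC)c1OC | intermediate
42 | protected octamer: rings A, B, C, E, F, G, H fully O-methylated; ring D with D1–O–ring C, D3–OH, D4–O–ring E, D5–OEt | COc1cc(OC)c(Oc2cc(OC)c(Oc3cc(OC)c(OC)c(OC)c3Oc3cc(O)c(Oc4c(Oc5cc(OC)c(OC)c(Oc6cc(OC)c(OC)c(OC)c6Oc6cc(OC)c(OC)c(OC)c6)c5)cc(OC)c(OC)c4OC)c(OCC)c3)c(OC)c2)c(OC)c1 | intermediate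
43 | CNP0309601.0 (free octamer) | Oc1cc(O)c(Oc2cc(O)c(Oc3cc(O)c(O)c(O)c3Oc3cc(O)c(Oc4c(Oc5cc(O)c(O)c(Oc6cc(O)c(O)c(O)c6Oc6cc(O)c(O)c(O)c6)c5)cc(O)c(O)c4O)c(O)c3)c(O)c2)c(O)c1 | target

**Step count**
Total: 19 steps. Longest linear sequence: 11 steps (steps 9 to 19, from 19 and 20).

**Steps most likely to fail**

1. Step 18. The vinylketene released from 37 may be consumed by dimerisation, or by acylating the phenol as it forms, before the bulky ynol ether intercepts it. In addition, 18 may oligomerise at the temperature needed for ring opening. The fallback sets out from 30 (with 13 as partner) and returns to the route at 43; ring D is brought in as a preformed arene.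
   - SNAr of the phenoxide of 30 on 5-bromo-2-fluoro-3-methoxybenzaldehyde (Cs2CO3, DMF, 100 °C; fluoride activated by the ortho formyl group) should give 5-bromo-3-methoxy-2-(E-F-G-H aryloxy)benzaldehyde F1.
   - Ullmann coupling of F1 with 13 (CuI, picolinic acid, K3PO4, DMSO, 100 °C) should give the octamer aldehyde F2.
   - mCPBA should convert F2 into the octamer aryl formate F3, and methanolysis should give the octamer phenol F4, which differs from 42 only in carrying OMe instead of OEt at D5.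
   - BBr3 as in step 19 should convert F4 into 43.

2. Step 8. The terminal aryloxyacetylene may oligomerise or hydrate during work-up and concentration, and excess n-BuLi may metalate the polymethoxyarene rings. The fallback sets out from 17 and returns at 18. The acetylide solution is quenched with chlorotriisopropylsilane to give the triisopropylsilyl-capped A-B-C ynol ether F5, which can be chromatographed and stored. Desilylation with Bu4NF in THF at −78 °C immediately before the benzannulation, with a quick cold filtration, should release 18.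

3. Step 19. Cleavage may stall part-way among the twenty alkyl ethers, and the free polyphenol may oxidise in air during isolation. The fallback sets out from 42 and returns at 43. The crude BBr3 product is not purified but acetylated (Ac2O, pyridine, DMAP) to the henicosaacetate of the octamer F6, which can be separated from partly methylated congeners on silica. Acid methanolysis (HCl generated from AcCl in MeOH, argon) should then give 43.

**Further compounds**
F1 | step 18 | 5-bromo-3-methoxy-2-(E-F-G-H aryloxy)benzaldehyde | O=Cc4cc(Br)cc(OC)c4Oc1c(Oc2cc(OC)c(OC)c(Oc3cc(OC)c(OC)c(OC)c3Oc3cc(OC)c(OC)c(OC)c3)c2)cc(OC)c(OC)c1OC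
F2 | step 18 | octamer aldehyde: 5-(A-B-C aryloxy)-3-methoxy-2-(E-F-G-H aryloxy)benzaldehyde | O=Cc4cc(Oc1c(Oc2c(OC)cc(Oc3c(OC)cc(OC)cc3OC)cc2OC)cc(OC)c(OC)c1OC)cc(OC)c4Oc1c(Oc2cc(OC)c(OC)c(Oc3cc(OC)c(OC)c(OC)c3Oc3cc(OC)c(OC)c(OC)c3)c2)cc(OC)c(OC)c1OC
F3 | step 18 | octamer aryl formate: 5-(A-B-C aryloxy)-3-methoxy-2-(E-F-G-H aryloxy)phenyl formate | O=COc4cc(Oc1c(Oc2c(OC)cc(Oc3c(OC)cc(OC)cc3OC)cc2OC)cc(OC)c(OC)c1OC)cc(OC)c4Oc1c(Oc2cc(OC)c(OC)c(Oc3cc(OC)c(OC)c(OC)c3Oc3cc(OC)c(OC)c(OC)c3)c2)cc(OC)c(OC)c1OC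
F4 | step 18 | octamer phenol: 5-(A-B-C aryloxy)-3-methoxy-2-(E-F-G-H aryloxy)phenol | Oc4cc(Oc1c(Oc2c(OC)cc(Oc3c(OC)cc(OC)cc3OC)cc2OC)cc(OC)c(OC)c1OC)cc(OC)c4Oc1c(Oc2cc(OC)c(OC)c(Oc3cc(OC)c(OC)c(OC)c3Oc3cc(OC)c(OC)c(OC)c3)c2)cc(OC)c(OC)c1OC
F5 | step 8 | triisopropylsilyl-capped A-B-C ynol ether | COc1cc(OC)c(Oc2cc(OC)c(Oc3cc(OC)c(OC)c(OC)c3OC#C[Si](C(C)C)(C(C)C)C(C)C)c(OC)c2)c(OC)c1
F6 | step 19 | henicosaacetate of the octamer 43 | CC(=O)Oc1cc(OC(C)=O)c(Oc2cc(OC(C)=O)c(Oc3cc(OC(C)=O)c(OC(C)=O)c(OC(C)=O)c3Oc3cc(OC(C)=O)c(Oc4c(Oc5cc(OC(C)=O)c(OC(C)=O)c(Oc6cc(OC(C)=O)c(OC(C)=O)c(OC(C)=O)c6Oc6cc(OC(C)=O)c(OC(C)=O)c(OC(C)=O)c6)c5)cc(OC(C)=O)c(OC(C)=O)c4OC(C)=O)c(OC(C)=O)c3)c(OC(C)=O)c2)c(OC(C)=O)c1
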